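The target is a mirror-symmetric trimer: a central butanoylphloroglucinol ring carries, through two CH2 bridges, two identical outer rings, each a 2-butanoyl-6,6-dimethylcyclohexane-1,3,5-trione (enolized; C1–C6 as in this name). Everything rests on cutting each outer ring at C2–C3 and C4–C5. In one operation the lithium enolate of methyl acetate (C3, C4) opens the enol lactone 3,3-dimethyl-6-propylpyran-2,4-dione at its lactone carbonyl (C5), and the 1,3-diketone enolate thereby released closes through C2 onto the acetate carbonyl (C3). The step exploits the alternating oxygenation at C1, C3, C5 around the non-enolizable quaternary C6. Two such rings are then joined at C4 to a bis-Mannich base of the central ring.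

Key step: step 3

Remark: all enolized tricarbonyl compounds are drawn and named as the single tautomer used in the target SMILES; the target has no stereocentre, so no stereocontrol is required. Compound 8 is needed in two equivalents for step 6.

Step 1
Reactants: 1 methyl 2,2-dimethyl-3-oxobutanoate; 2 butanoyl chloride
Product: 3 methyl 2,2-dimethyl-3,5-dioxooctanoate
Conditions: MgBr2·OEt2 (2.5 equiv), i-Pr2NEt (3 equiv), CH2Cl2, 0 °C → rt; aq. HCl work-up
Reagents that add atoms: none
Why: Soft enolization gives the magnesium enolate at the only enolizable position (the acetyl CH3, since C2 is quaternary), and its C-acylation by the acid chloride (crossed Claisen-type acylation of a ketone) should give the chelated 1,3-diketone.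

Step 2
Reactants: 3 methyl 2,2-dimethyl-3,5-dioxooctanoate
Product: 4 3,3-dimethyl-6-propyl-2H-pyran-2,4(3H)-dione
Conditions: conc. H2SO4, 0 °C → rt; poured onto ice, extraction
Reagents that add atoms: none
Why: Acid-promoted enol lactonization (6-exo-trig intramolecular transesterification of the methyl ester by the C5 enol oxygen with loss of methanol, as in pyranone formation from 3,5-dioxo esters) should give the enol lactone, which stays an activated acyl donor because its quaternary C3 forbids tautomerization to a 4-hydroxypyranone.

Step 3
Reactants: 4 3,3-dimethyl-6-propyl-2H-pyran-2,4(3H)-dione; 5 methyl acetate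
Product: 8 butyrylfilicinic acid (2-butanoyl-3,5-dihydroxy-6,6-dimethylcyclohexa-2,4-dien-1-one), via lithium 1-methoxyethenolate 6 (not isolated), via open-chain triketo ester 7 (not isolated)
Conditions: LiN(SiMe3)2 (3 equiv), 5 (3 equiv), THF, −78 °C; then 4, −78 → 0 °C; then MeOH, 50 °C; 1 M HCl
Reagents that add atoms: none
Why: Enolate 6 adds to the lactone carbonyl (pyran C2) of 4 and the tetrahedral intermediate expels the 1,3-diketone enolate (new ring bond C4–C5), giving triketo ester 7 as its dianion; once methanol allows proton exchange, the diketone enolate carbon attacks the methyl ester carbonyl and methoxide leaves (new ring bond C2–C3). The closest known reaction types are the Fujimoto–Belleau ring transformation of enol lactones by carbon nucleophiles and the Claisen-mode (Dieckmann) cyclization of 3,5,7-triketo esters to acylphloroglucinols. The ring closes in a 6-exo-trig (enolexo) Dieckmann mode, helped by the gem-dimethyl group at C6. No stereocentre is formed. The step needs attack at the lactone carbonyl and not at the vinylogous-ester carbonyl (pyran C4) or the enol-ether carbon (pyran C6), which the hard lithium enolate at −78 °C and the anhydride-like character of the enol ester should secure, and it needs Claisen over aldol closure, which should hold because both ketone groups are masked as enolates, aldol adducts cannot aromatize past the CMe2 carbon and revert, and only the Claisen path ends in the stabilized trione anion. The regiochemistry of closure is fixed because the diketone enolate is unmasked at exactly the carbon that becomes C2 and no other six-membered acylation is possible.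

Step 4
Reactants: 9 phloroglucinol (benzene-1,3,5-triol); 2 butanoyl chloride
Product: 10 1-(2,4,6-trihydroxyphenyl)butan-1-one
Conditions: AlCl3 (4 equiv), PhNO2–CH2Cl2, 0 → 60 °C; ice/aq. HCl
Reagents that add atoms: none
Why: Friedel–Crafts C-acylation of the electron-rich arene should stop at the mono-ketone because the first acyl group, chelated by the flanking hydroxyl groups, deactivates the ring.

Step 5
Reactants: 10 1-(2,4,6-trihydroxyphenyl)butan-1-one
Product: 11 1-{3,5-bis[(dimethylamino)methyl]-2,4,6-trihydroxyphenyl}butan-1-one
Conditions: Me2NCH2NMe2 (2.2 equiv), 1,4-dioxane, rt
Reagents that add atoms: N,N,N',N'-tetramethylmethanediamine, CN(C)CN(C)C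
Why: Double phenolic Mannich reaction, in which the acidic acylphloroglucinol protonates the aminal to an iminium ion that substitutes the only two free ring positions (C3 and C5), each activated by three hydroxyl groups.

Step 6
Reactants: 11 1-{3,5-bis[(dimethylamino)methyl]-2,4,6-trihydroxyphenyl}butan-1-one; 8 butyrylfilicinic acid (2 equivalents)
Product: 13 target (filixic acid BBB), via mono-bridged Mannich base 12 (not isolated)
Conditions: 8 (2.1 equiv), 1,4-dioxane, 90 °C, N2 stream
Reagents that add atoms: none
Why: The acidic trione 8 protonates each benzylic amine of 11, loss of dimethylamine gives an ortho-quinone methide, and Michael addition of the enol carbon C4 of 8 (Mannich-base alkylation of a 1,3-dicarbonyl compound) should give first 12 and then the target, with no free formaldehyde present to form a methylene-bis(filicinic acid).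

Compound list
1 | methyl 2,2-dimethyl-3-oxobutanoate | CC(=O)C(C)(C)C(=O)OC | starting material
2 | butanoyl chloride | CCCC(=O)Cl | starting material
3 | methyl 2,2-dimethyl-3,5-dioxooctanoate | CCCC(=O)CC(=O)C(C)(C)C(=O)OC | intermediate
4 | 3,3-dimethyl-6-propyl-2H-pyran-2,4(3H)-dione | CCCC1=CC(=O)C(C)(C)C(=O)O1 | intermediate
5 | methyl acetate | CC(=O)OC | starting material
6 | lithium 1-methoxyethenolate (lithium enolate of methyl acetate), not isolated | [Li+].[O-]C(=C)OC | intermediate
7 | methyl 4,4-dimethyl-3,5,7-trioxodecanoate (present as its dilithium bis-enolate), not isolated | CCCC(=O)CC(=O)C(C)(C)C(=O)CC(=O)OC | intermediate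
8 | butyrylfilicinic acid, 2-butanoyl-3,5-dihydroxy-6,6-dimethylcyclohexa-2,4-dien-1-one | CCCC(=O)C1=C(O)C=C(O)C(C)(C)C1=O | intermediate
9 | phloroglucinol (benzene-1,3,5-triol) | Oc1cc(O)cc(O)c1 | starting material
10 | 1-(2,4,6-trihydroxyphenyl)butan-1-one | CCCC(=O)c1c(O)cc(O)cc1O | intermediate
11 | 1-{3,5-bis[(dimethylamino)methyl]-2,4,6-trihydroxyphenyl}butan-1-one | CCCC(=O)c1c(O)c(CN(C)C)c(O)c(CN(C)C)c1O | intermediate
12 | mono-bridged Mannich base: the butanoylphloroglucinol ring carrying one CH2NMe2 group at C5 and, at C3, a CH2 link to C4 of one butyrylfilicinic acid ring; not isolated | CCCC(=O)c1c(O)c(CN(C)C)c(O)c(CC2=C(O)C(C)(C)C(=O)C(C(=O)CCC)=C2O)c1O | intermediate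
13 | filixic acid BBB: 1-(2,4,6-trihydroxyphenyl)butan-1-one ring whose C3 and C5 each carry a CH2 group bonded to C4 of a 2-butanoyl-3,5-dihydroxy-6,6-dimethylcyclohexa-2,4-dien-1-one ring; no stereocentre | CCCC(=O)C1=C(O)C(Cc2c(O)c(CC3=C(O)C(C)(C)C(=O)C(C(=O)CCC)=C3O)c(O)c(C(=O)CCC)c2O)=C(O)C(C)(C)C1=O | target

Total step count: 6
Longest linear sequence: 4 steps (steps 1, 2, 3 and 6); the second branch (steps 4, 5, 6) has 3.

Steps most likely to fail

Step 3. The open-chain dianion may close in an aldol mode instead of the Claisen mode. The enolate may also add to the vinylogous-ester carbonyl of 4, or deprotonate the propyl CH2 next to the enol ether, so that acyl transfer does not occur. The fallback abandons ring construction and takes the outer ring from the aromatic pool. It sets out from 10, whose dearomatizing geminal C-methylation (MeI, NaOMe, MeOH, 0 °C → rt) should give the gem-dimethyl trione directly. It comes back to the route at 8 and makes no new compound (F0).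

Step 6. Amine exchange and retro-Michael methylene transfer may scramble the bridges, or the reaction may stall after the first alkylation at 12. The fallback is the classical three-component condensation. It sets out from 10 and 8 (2 equivalents), which are condensed with 37% aqueous formaldehyde in 1% aqueous KOH at 0 °C. It passes through the mono-bridged compound norflavaspidic acid BB F1 and, after acidification with HCl and chromatographic removal of statistical by-products, comes back at 13.

Step 2. Lactonization may remain incomplete because methanol is not removed, or the enol lactone may be reopened by water during the quench. The fallback activates a free acid instead of exchanging the ester. It sets out from 3, which is saponified (LiOH, THF–H2O, rt; cold acidification with HCl to avoid decarboxylation) to 2,2-dimethyl-3,5-dioxooctanoic acid F2. Cyclodehydration through the mixed anhydride ((CF3CO)2O, CH2Cl2, 0 °C) should then close the enol lactone, coming back at 4.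

Further compounds
F0 | step 3 | none | none
F1 | step 6 | norflavaspidic acid BB, 1-(2,4,6-trihydroxyphenyl)butan-1-one carrying at C3 a CH2 link to C4 of one butyrylfilicinic acid ring | CCCC(=O)c1c(O)cc(O)c(CC2=C(O)C(C)(C)C(=O)C(C(=O)CCC)=C2O)c1O
F2 | step 2 | 2,2-dimethyl-3,5-dioxooctanoic acid | CCCC(=O)CC(=O)C(C)(C)C(=O)O
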